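**Plan**
- Retrosynthesis: the aryl PMB ether and a temporary C4–N bond are cut first, then both C–C bonds of the dihydropyran ring (C4–C4a and C3–C2) together. This gives a ketone-derived aryl enol ether and a two-carbon enecarbamate. The enol ether goes back to an aryl ester, made from a C17 acid (from natural phytol) and mono-protected 2,5-dimethylhydroquinone.
- Forward: phytol → C18 methyl ketone → C17 acid → aryl ester → aryl enol ether, so the side chain and both O1 bonds are in place before the heterocycle exists. The dihydropyran ring then arises in one cationic [4+2] annulation on the finished aromatic ring, and one reductive step removes the C4 nitrogen and the PMB group.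
- Enabling feature: O1 lies between C8a of the aromatic ring and the quaternary C2, so protonating the enol ether gives an oxocarbenium ion whose C4a=C8a–O1=C2 unit is a cationic 2-oxa-diene. C4a is the only unsubstituted carbon ortho to O1 (C8 carries a methyl group), so the ring can close at one place only.
- Stereochemistry: 4'R and 8'R come unchanged from C7 and C11 of phytol. 2R is set in the key step by the anion of a confined chiral Brønsted acid. The C4 centre formed alongside is removed in the last step.

Key step: step 6

Assumption: commercial natural phytol is taken as the (2E,7R,11R) isomer.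
Assumption: the sense of induction of the confined acid cannot be derived from first principles; the acid is used as whichever enantiomer forms the 2R adduct.

**Route**

Step 1
Reactants: 1 phytol, (2E,7R,11R)-3,7,11,15-tetramethylhexadec-2-en-1-ol
Product: 2 (6R,10R)-6,10,14-trimethylpentadecan-2-one
Conditions: O3, CH2Cl2–MeOH, −78 °C; then Me2S, −78 °C to rt
Reagents that add atoms: ozone, [O-][O+]=O
Why: Ozonolysis with reductive work-up cleaves the only C=C bond to the methyl ketone, and the two stereocenters are remote from any enolisable position and pass through unchanged.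

Step 2
Reactants: 2 (6R,10R)-6,10,14-trimethylpentadecan-2-one
Product: 3 (5R,9R)-5,9,13-trimethyltetradecanoic acid
Conditions: Br2, NaOH, H2O–1,4-dioxane, 0 °C to rt; then aq. HCl
Reagents that add atoms: sodium hydroxide, [Na+].[OH-]
Why: Haloform reaction: exhaustive bromination of the methyl flank followed by hydroxide cleavage of the tribromomethyl ketone should give the acid one carbon shorter, with no stereocenter near the reacting site.

Step 3
Reactants: 4 2,5-dimethylbenzene-1,4-diol
Product: 5 4-[(4-methoxyphenyl)methoxy]-2,5-dimethylphenol
Conditions: 4-MeOC6H4CH2Cl (half an equivalent relative to the diol), K2CO3, DMF, rt, under Ar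
Reagents that add atoms: 4-methoxybenzyl chloride, COc1ccc(CCl)cc1
Why: Williamson ether synthesis on a symmetric diol, so there is no regiochemical issue; the twofold excess of diol should hold back the bis-ether, and the unreacted diol is recovered.

Step 4
Reactants: 3 (5R,9R)-5,9,13-trimethyltetradecanoic acid; 5 4-[(4-methoxyphenyl)methoxy]-2,5-dimethylphenol
Product: 6 4-[(4-methoxyphenyl)methoxy]-2,5-dimethylphenyl (5R,9R)-5,9,13-trimethyltetradecanoate
Conditions: N,N'-dicyclohexylcarbodiimide (DCC), 4-(dimethylamino)pyridine (cat.), CH2Cl2, 0 °C to rt
Reagents that add atoms: none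
Why: Steglich esterification acylates the phenol through the acylpyridinium ion under neutral conditions that leave the PMB ether and the stereocenters alone.

Step 5
Reactants: 6 4-[(4-methoxyphenyl)methoxy]-2,5-dimethylphenyl (5R,9R)-5,9,13-trimethyltetradecanoate
Product: 7 1-[(4-methoxyphenyl)methoxy]-2,5-dimethyl-4-{[(6R,10R)-6,10,14-trimethylpentadec-1-en-2-yl]oxy}benzene
Conditions: Tebbe reagent Cp2Ti(CH2)(Cl)AlMe2, pyridine (cat.), THF–toluene, −40 °C to rt; basic work-up, basic Al2O3
Reagents that add atoms: Tebbe reagent, C[Al-]1(C)C[Ti]([Cl+]1)(C2C=CC=C2)C3C=CC=C3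
Why: Tebbe methylenation of an aryl ester through the oxatitanacyclobutane should give the 1,1-disubstituted aryl enol ether without enolisation, since the titanium methylidene is non-basic.

Step 6
Reactants: 7 1-[(4-methoxyphenyl)methoxy]-2,5-dimethyl-4-{[(6R,10R)-6,10,14-trimethylpentadec-1-en-2-yl]oxy}benzene; 8 benzyl N-ethenylcarbamate
Product: 9 benzyl N-[(2R)-6-[(4-methoxyphenyl)methoxy]-2,5,8-trimethyl-2-[(4R,8R)-4,8,12-trimethyltridecyl]-3,4-dihydro-2H-chromen-4-yl]carbamate (both epimers at C-4)
Conditions: C2-symmetric imidodiphosphoric acid HN[P(=O)(O2C20H10Ar2)]2 (each O2C20H10Ar2 a 3,3'-diaryl-1,1'-binaphthalene-2,2'-diolate, Ar = 2,4,6-Et3C6H2; 5 mol% of the enantiomer that delivers the 2R configuration), 5 Å molecular sieves, toluene, −20 °C; the enecarbamate in excess (2.5 equiv), the enol ether added slowly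
Reagents that add atoms: none
Why: Proposed new method: the confined acid protonates the CH2 terminus of the aryl enol ether to give an O-aryl oxocarbenium ion held as a contact ion pair, whose C4a=C8a–O1=C2 unit is a cationic 2-oxa-diene; the enecarbamate, bound to the same anion through its N–H, adds with its CH2 carbon to C2 (C3–C2 bond), and the N-acyliminium ion left at C4 is taken by C4a in a Friedel–Crafts step (C4–C4a bond), the proton lost from C4a returning to the catalyst, so that the step is a net addition in which every atom of both reactants stays in the product. The closest known reaction types are the chiral-phosphoric-acid-catalysed Povarov reaction of N-aryl iminium ions with enecarbamates and the Lewis-acid-promoted oxa-Povarov reaction of aldehyde-derived aryl oxocarbenium ions with alkenes; a ketone-derived aryl oxocarbenium ion under chiral-anion control has not been shown. The dihydropyran ring closes as a stepwise polar [4+2] annulation, its second bond by 6-exo-trig attack of the aromatic carbon on the exocyclic iminium carbon. C2 is set in the first bond formation by the catalyst alone, whose anion pocket must tell the methyl group from the CH2 of the long chain on a planar cation, as confined imidodiphosphate-type anions do with small unfunctionalised alkyl groups in oxocarbenium intermediates of acetalisations; the remote 4' and 8' centres should have no influence, and the C4 centre is uncontrolled but is removed in step 7. The step needs protonation of the enol ether in preference to the enecarbamate and cross-addition over self-addition, which the alkyl-substituted and therefore more readily protonated enol ether double bond, the excess of the more nucleophilic N–H enecarbamate and the slow addition of the enol ether should secure, and it needs a single site of closure, which the substrate secures because C4a is the only unsubstituted carbon ortho to O1 and C7 is out of reach of the three-atom tether.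

Step 7
Reactants: 9 benzyl N-[(2R)-6-[(4-methoxyphenyl)methoxy]-2,5,8-trimethyl-2-[(4R,8R)-4,8,12-trimethyltridecyl]-3,4-dihydro-2H-chromen-4-yl]carbamate
Product: 11 (2R,4'R,8'R)-beta-tocopherol, via phenol carbamate 10 (not isolated)
Conditions: Et3SiH (6 equiv), CF3CO2H–CH2Cl2 (1:3), 0 °C to rt
Reagents that add atoms: none
Why: Trifluoroacetic acid should cleave the PMB aryl ether and then ionise the benzylic C4–N bond of the phenol carbamate (SN1, cation stabilised by the ortho ring oxygen O1 and the 5-methyl group, as in the acid cleavage of alkoxybenzyl carbamates), and triethylsilane reduces both cations (ionic hydrogenation), which erases the C4 centre and leaves the four bonds of C2 untouched.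

**Compound list**
1 | phytol, (2E,7R,11R)-3,7,11,15-tetramethylhexadec-2-en-1-ol | OC/C=C(\C)CCC[C@H](C)CCC[C@H](C)CCCC(C)C | starting material
2 | (6R,10R)-6,10,14-trimethylpentadecan-2-one | CC(=O)CCC[C@H](C)CCC[C@H](C)CCCC(C)C | intermediate
3 | (5R,9R)-5,9,13-trimethyltetradecanoic acid | OC(=O)CCC[C@H](C)CCC[C@H](C)CCCC(C)C | intermediate
4 | 2,5-dimethylbenzene-1,4-diol | Cc1cc(O)c(C)cc1O | starting material
5 | 4-[(4-methoxyphenyl)methoxy]-2,5-dimethylphenol | Cc1cc(OCc2ccc(OC)cc2)c(C)cc1O | intermediate
6 | 4-[(4-methoxyphenyl)methoxy]-2,5-dimethylphenyl (5R,9R)-5,9,13-trimethyltetradecanoate | O=C(CCC[C@H](C)CCC[C@H](C)CCCC(C)C)Oc1cc(C)c(OCc2ccc(OC)cc2)cc1C | intermediate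
7 | 1-[(4-methoxyphenyl)methoxy]-2,5-dimethyl-4-{[(6R,10R)-6,10,14-trimethylpentadec-1-en-2-yl]oxy}benzene | C=C(CCC[C@H](C)CCC[C@H](C)CCCC(C)C)Oc1cc(C)c(OCc2ccc(OC)cc2)cc1C | intermediate
8 | benzyl N-ethenylcarbamate | C=CNC(=O)OCc1ccccc1 | starting material
9 | benzyl N-[(2R)-6-[(4-methoxyphenyl)methoxy]-2,5,8-trimethyl-2-[(4R,8R)-4,8,12-trimethyltridecyl]-3,4-dihydro-2H-chromen-4-yl]carbamate, both epimers at C-4 | Cc1cc(OCc3ccc(OC)cc3)c(C)c2c1O[C@](C)(CCC[C@H](C)CCC[C@H](C)CCCC(C)C)CC2NC(=O)OCc4ccccc4 | intermediate
10 | benzyl N-[(2R)-6-hydroxy-2,5,8-trimethyl-2-[(4R,8R)-4,8,12-trimethyltridecyl]-3,4-dihydro-2H-chromen-4-yl]carbamate, both epimers at C-4 | Cc1cc(O)c(C)c2c1O[C@](C)(CCC[C@H](C)CCC[C@H](C)CCCC(C)C)CC2NC(=O)OCc3ccccc3 | intermediate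
11 | (2R,4'R,8'R)-beta-tocopherol, (2R)-2,5,8-trimethyl-2-[(4R,8R)-4,8,12-trimethyltridecyl]-3,4-dihydro-2H-chromen-6-ol | Cc1cc(O)c(C)c2c1O[C@](C)(CCC[C@H](C)CCC[C@H](C)CCCC(C)C)CC2 | target

**Step count and risks**

Total step count: 7. Longest linear sequence: 6 (steps 1, 2, 4, 5, 6, 7 from phytol).

Steps most likely to fail:

1. Step 6. The anion may discriminate poorly between the methyl and methylene flanks of the oxocarbenium ion, giving poor facial selectivity at C2. The acid may protonate the enecarbamate instead of the enol ether, so that the enecarbamate oligomerises or the enol ether adds to its own oxocarbenium ion, and traces of water may hydrolyse the enol ether. The fallback uses known chemistry and sets out from 1 and 4. Friedel–Crafts allylation and ring closure of 2,5-dimethylhydroquinone (in excess, to hold back double annulation) with phytol (ZnCl2, HCl, ethyl acetate, 60 °C) should give (2RS,4'R,8'R)-beta-tocopherol F1. Its 2R epimer would then be separated from the 2S epimer by preparative chromatography on a chiral stationary phase (cellulose tris(3,5-dimethylphenylcarbamate)). The fallback comes back to the route at 11.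

2. Step 7. The C4–N bond may ionise too slowly at temperatures the liberated electron-rich phenol tolerates. The PMB cation may C-benzylate the aromatic ring before the silane captures it. Prolonged acid exposure may open the tertiary aryl ether reversibly and erode C2. The fallback avoids acid and sets out from 9. Hydrogenolysis (H2, Pd/C (palladium on carbon), ethyl acetate–ethanol) should remove the benzyloxycarbonyl and PMB groups to give (2R)-4-amino-beta-tocopherol F2. Direct reductive deamination of this primary benzylic amine through the isodiazene (N-(benzyloxy)-N-(pivaloyloxy)-4-(trifluoromethyl)benzamide, MeCN, 45 °C) then replaces C4–N by C4–H. The fallback comes back to the route at 11.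

3. Step 5. Methylenation may be incomplete, and the acid-labile enol ether may be hydrolysed back to ketone and phenol during work-up and chromatography. The fallback builds the C–O bond by cross-coupling and sets out from 2 and 5. Kinetic enolisation of 2 at the methyl side (LiN(iPr)2, THF, −78 °C) and trapping with PhNTf2 should give (6R,10R)-6,10,14-trimethylpentadec-1-en-2-yl trifluoromethanesulfonate F3. Palladium-catalysed C–O coupling with 5 (Pd2(dba)3 as a zerovalent palladium source, dba = dibenzylideneacetone, 2-(di-tert-butylphosphino)biphenyl, NaOtBu, toluene, 80 °C) then gives the enol ether. The fallback comes back to the route at 7.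

**Further compounds**
F1 | step 6 | (2RS,4'R,8'R)-beta-tocopherol, epimeric at C2 | Cc1cc(O)c(C)c2c1OC(C)(CCC[C@H](C)CCC[C@H](C)CCCC(C)C)CC2
F2 | step 7 | (2R)-4-amino-2,5,8-trimethyl-2-[(4R,8R)-4,8,12-trimethyltridecyl]-3,4-dihydro-2H-chromen-6-ol, both epimers at C-4 | Cc1cc(O)c(C)c2c1O[C@](C)(CCC[C@H](C)CCC[C@H](C)CCCC(C)C)CC2N
F3 | step 5 | (6R,10R)-6,10,14-trimethylpentadec-1-en-2-yl trifluoromethanesulfonate | C=C(OS(=O)(=O)C(F)(F)F)CCC[C@H](C)CCC[C@H](C)CCCC(C)C
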